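The spiro-dihydropyran is made last by a hetero-Diels–Alder reaction of a β-triketone-derived oxadiene with the exocyclic methylene of an octalin diene. Everything rests on disconnecting the methyl/isopropyl-bearing cyclohexane ring of the octalin half between its isopropyl-bearing carbon (C8′) and the olefinic ring-fusion carbon (C8a′). The key step exploits the C1′=C8a′ double bond next to the spiro carbon as a latent cyclohexenone. A silylium-triggered, hydride-terminated cation–olefin cyclization of a citronellal-derived 4-(6-methylhept-5-en-2-yl)cyclohex-2-enone makes this bond: the enone β-carbon captures the prenyl terminus, which becomes the isopropyl group, its stereocentre relayed from the two existing centres through a chair. The resulting regiodefined silyl enol ether lets the ring-fusion double bond be restored.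

Key step: step 3

Remark (assumption): 12 and 14 are written as diketo forms and 14 without alkene geometry; both exist as interconverting enol or E/Z forms, and the minor isomers of the final cycloaddition are taken to be separable by chromatography.

Step 1
Reactants: 1 (R)-citronellal; 2 methyl vinyl ketone
Product: 3 (2R,3R)-3,7-dimethyl-2-(3-oxobutyl)oct-6-enal
Conditions: (R)-2-[methoxy(diphenyl)methyl]pyrrolidine (5 mol %), ethyl 3,4-dihydroxybenzoate (20 mol %), 2 (1.5 equiv), neat, 4 °C
Reagents that add atoms: none
Why: Enamine-catalysed Michael addition of an aldehyde to an enone (diarylprolinol ether with catechol co-catalyst): the E-enamine is attacked on the face away from the CPh2OMe group, so the (R)-catalyst should set the new α-centre as 2R under catalyst control, while the 3R centre is bought with citronellal.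

Step 2
Reactants: 3 (2R,3R)-3,7-dimethyl-2-(3-oxobutyl)oct-6-enal
Product: 4 (4R)-4-[(2R)-6-methylhept-5-en-2-yl]cyclohex-2-en-1-one
Conditions: KOH (0.1 M aq.), n-Bu4NOH (10 mol %), THF–Et2O, reflux
Reagents that add atoms: none
Why: Intramolecular aldol condensation (second half of a Robinson annulation): the methyl ketone enolate closes onto the aldehyde and E1cB dehydration gives the enone, the α-branched aldehyde cyclising faster than it enolises so that C4 keeps its configuration (it is γ once the enone exists); no new stereocentre.

Step 3
Reactants: 4 (4R)-4-[(2R)-6-methylhept-5-en-2-yl]cyclohex-2-en-1-one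
Product: 5 triethyl{[(4aR,5R,8S,8aS)-5-methyl-8-(propan-2-yl)-3,4,4a,5,6,7,8,8a-octahydronaphthalen-2-yl]oxy}silane
Conditions: Et3SiH (4 equiv), Tf2NH (10 mol %, gives Et3SiNTf2 in situ), 2,6-di-tert-butyl-4-methylpyridine (5 mol %), CH2Cl2, −78 → −40 °C; Et3N quench
Reagents that add atoms: triethylsilane, CC[SiH](CC)CC
Why: Proposed new method: Et3Si+ O-silylates the enone to a 1-silyloxyallyl cation whose β-carbon (C3 of the cyclohexenone) is attacked by the less substituted carbon of the pendant trisubstituted alkene, and the resulting tertiary cation abstracts hydride from Et3SiH, which creates the isopropyl group, regenerates Et3Si+ and leaves the enol as its regiodefined silyl ether. The closest known reaction types are the Lewis acid-induced conjugate addition of alkenes to enones (zwitterion/ene manifold), silane-terminated Prins-type cation–olefin cyclizations and silylium-catalysed 1,4-hydrosilylation of enones. The new six-membered ring closes in a 6-exo-trig mode (both π bonds exocyclic to the forming ring) through a chair-like, cis-decalin-type transition state. The isopropyl-bearing centre is set by that chair: axial attack on the half-chair enone places the old ring axial on the new one, the side-chain methyl (fixed relative to C4 in step 1) is then equatorial and the Me2C= terminus must be equatorial to avoid a syn-diaxial clash, which gives isopropyl trans to methyl; the cis ring-fusion CH is temporary and is erased in step 4. The step needs cyclization to outrun direct 1,4-hydrosilylation (tethered π-nucleophile, −78 °C, weak neutral hydride donor) and hydride capture to outrun 1,2-hydride shift, proton loss or cyclobutane collapse (excess silane; the all-equatorial zwitterion could only close to a strained trans-fused cyclobutane).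

Step 4
Reactants: 5 triethyl{[(4aR,5R,8S,8aS)-5-methyl-8-(propan-2-yl)-3,4,4a,5,6,7,8,8a-octahydronaphthalen-2-yl]oxy}silane
Product: 6 (4aR,5R,8S)-5-methyl-8-(propan-2-yl)-4,4a,5,6,7,8-hexahydronaphthalen-2(3H)-one
Conditions: Pd(OAc)2 (1.1 equiv), MeCN–CH2Cl2, 25–40 °C
Reagents that add atoms: none
Why: Saegusa–Ito oxidation: the Pd(II) enolate formed from the regiodefined silyl enol ether loses its only β-hydrogen (the ring-fusion H), which restores the conjugated ring-fusion alkene, removes the temporary stereocentre and leaves the three others untouched.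

Step 5
Reactants: 6 (4aR,5R,8S)-5-methyl-8-(propan-2-yl)-4,4a,5,6,7,8-hexahydronaphthalen-2(3H)-one
Product: 7 (1S,4R,4aR)-4-methyl-7-methylidene-1-(propan-2-yl)-1,2,3,4,4a,5,6,7-octahydronaphthalene
Conditions: Ph3PCH3Br (1.5 equiv), KOtBu (1.4 equiv), THF, 0 °C → rt
Reagents that add atoms: methyltriphenylphosphonium bromide (as its ylide), C[P+](c1ccccc1)(c1ccccc1)c1ccccc1.[Br-]
Why: Wittig methylenation of the enone carbonyl (1,2-addition) gives the cross-conjugated exocyclic diene; no new stereocentre, and the low temperature and fast olefination should keep the γ-stereocentres from epimerising through the dienolate.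

Step 6
Reactants: 8 methyl 2,4,6-trihydroxybenzoate
Product: 9 methyl 2,6-dihydroxy-4-methoxybenzoate
Conditions: Me2SO4 (1.05 equiv), K2CO3 (1.1 equiv), acetone, rt
Reagents that add atoms: dimethyl sulfate, COS(=O)(=O)OC
Why: Williamson O-methylation: the 4-OH, para to the ester and not hydrogen-bonded to it, is the most acidic and most nucleophilic phenol, so one equivalent of Me2SO4 should methylate it selectively; no stereocentre.

Step 7
Reactants: 9 methyl 2,6-dihydroxy-4-methoxybenzoate
Product: 10 methyl 4-methoxy-3,5,5-trimethyl-2,6-dioxocyclohex-3-ene-1-carboxylate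
Conditions: NaOMe (4 equiv), MeI (4.5 equiv), MeOH, 0 °C → rt
Reagents that add atoms: iodomethane, CI
Why: Dearomatising C-methylation of a phloroglucinol-type dianion in methanol: C3 and C5 are methylated and the third methyl enters an already methylated carbon, which fixes the enol ether between CMe and CMe2 while the ester blocks the carbon between the two carbonyls; no stereocentre.

Step 8
Reactants: 10 methyl 4-methoxy-3,5,5-trimethyl-2,6-dioxocyclohex-3-ene-1-carboxylate
Product: 12 5-methoxy-4,6,6-trimethylcyclohex-4-ene-1,3-dione, via β-keto acid 11 (not isolated)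
Conditions: LiOH·H2O (3 equiv), THF–H2O, 40 °C; then 1 M HCl to pH 3, 0 → 25 °C
Reagents that add atoms: none
Why: Saponification of the β-keto ester and decarboxylation of the β-keto acid on mild acidification; the vinylogous methyl ester should survive because the substrate is a delocalised enolate under hydroxide and pH 3 at room temperature is too mild to hydrolyse it; no stereocentre.

Step 9
Reactants: 7 (1S,4R,4aR)-4-methyl-7-methylidene-1-(propan-2-yl)-1,2,3,4,4a,5,6,7-octahydronaphthalene; 12 5-methoxy-4,6,6-trimethylcyclohex-4-ene-1,3-dione; 13 2-methylpropanal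
Product: 15 CNP0194760.3, via heterodiene 14 (not isolated)
Conditions: 12 (1.2 equiv), 13 (1.5 equiv), L-proline (20 mol %), 4 Å MS, toluene, 25 → 80 °C
Reagents that add atoms: none
Why: Domino Knoevenagel/inverse-electron-demand hetero-Diels–Alder reaction: proline condenses 12 with 13 to heterodiene 14, whose more electron-poor oxadiene (the C=O next to CMe2) adds across the exocyclic C=CH2 of 7 with O bonding to the ring carbon; the spiro centre should arise from axial C–O bond formation on the ring face opposite the pseudo-axial ring-fusion H, and the CH(iPr) centre from the endo orientation of the vinyl arm (oxadiene over the flat C=C side), with minor regio- and stereoisomers removed by chromatography.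

Compound list
1 | (R)-citronellal, (3R)-3,7-dimethyloct-6-enal | O=CC[C@H](C)CCC=C(C)C | starting material
2 | methyl vinyl ketone (but-3-en-2-one) | CC(=O)C=C | starting material
3 | (2R,3R)-3,7-dimethyl-2-(3-oxobutyl)oct-6-enal | CC(=O)CC[C@@H](C=O)[C@H](C)CCC=C(C)C | intermediate
4 | (4R)-4-[(2R)-6-methylhept-5-en-2-yl]cyclohex-2-en-1-one | O=C1C=C[C@@H]([C@H](C)CCC=C(C)C)CC1 | intermediate
5 | triethyl{[(4aR,5R,8S,8aS)-5-methyl-8-(propan-2-yl)-3,4,4a,5,6,7,8,8a-octahydronaphthalen-2-yl]oxy}silane (cis-fused; isopropyl trans to methyl) | CC[Si](CC)(CC)OC1=C[C@H]2[C@H](C(C)C)CC[C@@H](C)[C@H]2CC1 | intermediate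
6 | (4aR,5R,8S)-5-methyl-8-(propan-2-yl)-4,4a,5,6,7,8-hexahydronaphthalen-2(3H)-one | O=C1C=C2[C@H](C(C)C)CC[C@@H](C)[C@H]2CC1 | intermediate
7 | (1S,4R,4aR)-4-methyl-7-methylidene-1-(propan-2-yl)-1,2,3,4,4a,5,6,7-octahydronaphthalene | C=C1C=C2[C@H](C(C)C)CC[C@@H](C)[C@H]2CC1 | intermediate
8 | methyl 2,4,6-trihydroxybenzoate | COC(=O)c1c(O)cc(O)cc1O | starting material
9 | methyl 2,6-dihydroxy-4-methoxybenzoate | COC(=O)c1c(O)cc(OC)cc1O | intermediate
10 | methyl 4-methoxy-3,5,5-trimethyl-2,6-dioxocyclohex-3-ene-1-carboxylate | COC(=O)C1C(=O)C(C)=C(OC)C(C)(C)C1=O | intermediate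
11 | 4-methoxy-3,5,5-trimethyl-2,6-dioxocyclohex-3-ene-1-carboxylic acid | OC(=O)C1C(=O)C(C)=C(OC)C(C)(C)C1=O | intermediate (not isolated)
12 | 5-methoxy-4,6,6-trimethylcyclohex-4-ene-1,3-dione | COC1=C(C)C(=O)CC(=O)C1(C)C | intermediate
13 | 2-methylpropanal (isobutyraldehyde) | CC(C)C=O | starting material
14 | 5-methoxy-4,6,6-trimethyl-2-(2-methylpropylidene)cyclohex-4-ene-1,3-dione | COC1=C(C)C(=O)C(=CC(C)C)C(=O)C1(C)C | intermediate (not isolated)
15 | CNP0194760.3, (2S,4R,4a′R,5′R,8′S)-7-methoxy-5′,6,8,8-tetramethyl-4,8′-di(propan-2-yl)-3,3′,4,4′,4a′,5′,6′,7′-octahydro-8′H-spiro[chromene-2,2′-naphthalen]-5(8H)-one | COC1=C(C)C(=O)C2=C(O[C@]3(C=C4[C@H](C(C)C)CC[C@@H](C)[C@H]4CC3)C[C@@H]2C(C)C)C1(C)C | target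

Total step count: 9. Longest linear sequence: 6 (steps 1, 2, 3, 4, 5, 9); the dione branch (steps 6, 7, 8) joins at step 9.

Steps most likely to fail

Step 3 (Proposed new method). The silyl-activated enone may be reduced directly by the silane before the alkene engages. The tertiary cation may also escape hydride capture by 1,2-hydride shifts, proton loss or collapse to a cyclobutane, and adventitious acid may protodesilylate the product and erase the enolate regiochemistry. Fallback with known chemistry: setting out from 4, a thermal (toluene, sealed tube, about 250 °C) or Me2AlCl-promoted intramolecular ene reaction through the same chair should give the cis-fused ketone (4aR,5R,8R,8aR)-5-methyl-8-(prop-1-en-2-yl)octahydronaphthalen-2(1H)-one F1. Chemoselective hydrogenation of its 1,1-disubstituted alkene (H2, (Ph3P)3RhCl, benzene) gives (4aR,5R,8S,8aS)-5-methyl-8-(propan-2-yl)octahydronaphthalen-2(1H)-one F2. Thermodynamic enol silylation (Et3SiCl, NaI, Et3N, MeCN), which in cis-fused 2-decalones goes toward the ring-fusion side, comes back to the route at 5.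

Step 9. The heterodiene may be drained by Michael addition of a second molecule of 12 (bis-adduct), and at 80 °C the choice between the two carbonyls and the facial and endo selectivity may erode. Fallback: setting out from 12 and 13, a three-component condensation with thiophenol (cat. piperidine, CH2Cl2) gives the storable sulfide 5-methoxy-4,6,6-trimethyl-2-[2-methyl-1-(phenylsulfanyl)propyl]cyclohex-4-ene-1,3-dione F3. Oxidation with mCPBA (1 equiv, −78 °C) gives the sulfoxide 2-[1-(benzenesulfinyl)-2-methylpropyl]-5-methoxy-4,6,6-trimethylcyclohex-4-ene-1,3-dione F4. Its syn-elimination at 0–25 °C releases 14 stoichiometrically, free of amine and of 12, so that the cycloaddition with 7 can be run at low temperature under Lewis acid catalysis (Sc(OTf)3, CH2Cl2, −20 °C); this comes back to the route at 15.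

Step 8. Hydroxide may attack the vinylogous methyl ester or open the trione ring by retro-Claisen cleavage instead of cleaving the hindered, enolised ester. Fallback: setting out from 9, the ester is cleaved before dearomatisation (NaOH aq., reflux) to give 2,6-dihydroxy-4-methoxybenzoic acid F5. C-trimethylation of its sodium salt (NaOMe, MeI, MeOH) and acidification to pH 3 at 0–25 °C lead through 11 (not isolated) back to the route at 12.

Further compounds
F1 | step 3 | (4aR,5R,8R,8aR)-5-methyl-8-(prop-1-en-2-yl)octahydronaphthalen-2(1H)-one | O=C1C[C@H]2[C@H](C(C)=C)CC[C@@H](C)[C@H]2CC1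
F2 | step 3 | (4aR,5R,8S,8aS)-5-methyl-8-(propan-2-yl)octahydronaphthalen-2(1H)-one | O=C1C[C@H]2[C@H](C(C)C)CC[C@@H](C)[C@H]2CC1
F3 | step 9 | 5-methoxy-4,6,6-trimethyl-2-[2-methyl-1-(phenylsulfanyl)propyl]cyclohex-4-ene-1,3-dione | COC1=C(C)C(=O)C(C(Sc2ccccc2)C(C)C)C(=O)C1(C)C
F4 | step 9 | 2-[1-(benzenesulfinyl)-2-methylpropyl]-5-methoxy-4,6,6-trimethylcyclohex-4-ene-1,3-dione | COC1=C(C)C(=O)C(C(S(=O)c2ccccc2)C(C)C)C(=O)C1(C)C
F5 | step 8 | 2,6-dihydroxy-4-methoxybenzoic acid | OC(=O)c1c(O)cc(OC)cc1O
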